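**Plan**
- Retrosynthesis: the phenols are unmasked last from benzyl ethers. The two CH2OH groups come from a cis-fused γ-lactone bridging C3 and C4. The lactone comes from a C4 vinyl group and a spiro Meldrum's acid unit on C3.
- The oxolane O1–C2–C3–C4–C5 is then cut at O1–C2 and C3–C4. The O1–C5–C4 unit (aryl on C5, vinyl on C4 as a masked CH2OH) is an aryl vinyl epoxide. The C2–C3 unit (aryl on C2, two acyl groups on C3) is an arylidene Meldrum's acid.
- The feature that allows the key step is a ring oxygen on C5 next to an allyl-bearing C4, facing an electron-poor C2=C3 alkene. This fits a zwitterionic [3+2] annulation under zerovalent palladium.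
- Forward: one aldehyde supplies both partners (diene then epoxide; Knoevenagel adduct). The annulation closes the oxolane. Vinyl cleavage and reduction close the lactone as a second ring, which LiAlH4 reopens. Hydrogenolysis ends the route.
- Stereochemistry: C5 from a Shi epoxidation; C4 by net retention in the palladium step; C2 in the ring closure under ligand control; C3 by the obligatory cis fusion of the lactone.

Key step: step 4

Ring numbering used throughout: O1, C2 (aryl carbon from the arylidene), C3, C4, C5 (aryl carbon from the epoxide). In this numbering the target is (2S,3S,4R,5S): the C2 aryl and both CH2OH groups are mutually cis, and the C5 aryl is trans to them.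

Step 4 uses whichever antipode of the ligand proves to be matched to (2R,3R)-4.

**Step 1**
Reactants: 1 4-(benzyloxy)-3-methoxybenzaldehyde; 2 diethyl prop-2-en-1-ylphosphonate
Product: 3 1-(benzyloxy)-4-[(1E)-buta-1,3-dien-1-yl]-2-methoxybenzene
Conditions: 2, n-BuLi, THF–HMPA, −78 °C; then 1, −78 °C → rt
Reagents that add atoms: none
Why: Horner–Wadsworth–Emmons olefination: the lithiated allylphosphonate adds through its α-carbon to the aryl aldehyde and the adduct loses diethyl phosphate on warming to give the conjugated diene with the (E) geometry that the epoxidation requires; benzyl and methyl ethers are inert.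

**Step 2**
Reactants: 3 1-(benzyloxy)-4-[(1E)-buta-1,3-dien-1-yl]-2-methoxybenzene
Product: 4 (2R,3R)-2-[4-(benzyloxy)-3-methoxyphenyl]-3-ethenyloxirane
Conditions: D-fructose-derived ketone catalyst (1,2:4,5-di-O-isopropylidene-β-D-erythro-2,3-hexodiulo-2,6-pyranose, 30 mol %), KHSO5 (Oxone), K2CO3, Bu4NHSO4, MeCN–CH2(OMe)2/aq. Na2B4O7 buffer, 0 °C
Reagents that add atoms: potassium peroxymonosulfate KHSO5, SMILES [K+].[O-]S(=O)(=O)OO
Why: Shi asymmetric epoxidation: the dioxirane formed from the ketone and KHSO5 reacts through a spiro transition state with the trans-disubstituted styrenyl double bond in preference to the monosubstituted vinyl group, and the D-fructose-derived ketone delivers oxygen to the face that gives (R,R)-epoxides from trans-1-aryl alkenes, which sets C5 and the future C4 together; the basic buffer keeps the acid-labile benzylic epoxide intact.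

**Step 3**
Reactants: 1 4-(benzyloxy)-3-methoxybenzaldehyde; 5 2,2-dimethyl-1,3-dioxane-4,6-dione (Meldrum's acid)
Product: 6 5-[[4-(benzyloxy)-3-methoxyphenyl]methylidene]-2,2-dimethyl-1,3-dioxane-4,6-dione
Conditions: piperidine (10 mol %), AcOH (10 mol %), EtOH, rt
Reagents that add atoms: none
Why: Knoevenagel condensation of an aromatic aldehyde with the strongly C–H-acidic Meldrum's acid under piperidinium acetate catalysis, driven by crystallisation of the arylidene product; no stereocentre is formed.

**Step 4**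
Reactants: 4 (2R,3R)-2-[4-(benzyloxy)-3-methoxyphenyl]-3-ethenyloxirane; 6 5-[[4-(benzyloxy)-3-methoxyphenyl]methylidene]-2,2-dimethyl-1,3-dioxane-4,6-dione
Product: 7 (1R,3S,4S)-1,3-bis[4-(benzyloxy)-3-methoxyphenyl]-4-ethenyl-8,8-dimethyl-2,7,9-trioxaspiro[4.5]decane-6,10-dione (oxolane numbering: aryl groups 2,5-trans; vinyl trans to the C5 aryl and cis to the C2 aryl)
Conditions: Pd2(dba)3·CHCl3 (2.5 mol %), trans-N,N'-(cyclohexane-1,2-diyl)bis[2-(diphenylphosphanyl)benzamide] (7.5 mol %, the enantiomer that gives 7), toluene, rt, slow addition of 4 to 6 (1.3 equiv)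
Reagents that add atoms: none
Why: Zerovalent palladium ionises the allylic C–O bond of 4 anti to the leaving oxygen to give a zwitterionic π-allyl complex with the alkoxide on C5; the alkoxide adds reversibly to the benzylidene carbon of 6 (O1–C2) and the Meldrum's acid anion so formed attacks the internal allyl terminus anti to the metal (C3–C4), which releases the catalyst. The closest known reaction type is the zerovalent-palladium-catalysed [3+2] annulation of vinyl oxiranes with doubly activated alkenes, and the Meldrum's acid acceptor is chosen over the malonate because it is far more electrophilic and so traps the alkoxide before the zwitterion can isomerise by hydride shift to the aryl allyl ketone. The oxolane closes in a 5-exo attack of the stabilised carbanion on the π-allyl unit, which is favoured over 7-endo attack at the distal terminus. C5 keeps the epoxide configuration because its C–O bond is never broken, C4 is formed with net retention (two inversions) and therefore with vinyl trans to the C5 aryl, and C2 is decided only in the ring closure, where the two C2-epimeric oxa-Michael adducts interconvert (Curtin–Hammett) and the chiral pocket of the ligand, matched to the substrate, is relied on to favour the closure that places the C2 aryl trans to the C5 aryl. The step needs capture to outrun isomerisation (secured by slow addition of 4 to an excess of the highly electrophilic 6) and needs 2,5-trans selectivity, which the ring itself does not bias strongly and which is the least certain point of the route.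

**Step 5**
Reactants: 7 (1R,3S,4S)-1,3-bis[4-(benzyloxy)-3-methoxyphenyl]-4-ethenyl-8,8-dimethyl-2,7,9-trioxaspiro[4.5]decane-6,10-dione
Product: 8 (1R,3S,4S)-1,3-bis[4-(benzyloxy)-3-methoxyphenyl]-8,8-dimethyl-6,10-dioxo-2,7,9-trioxaspiro[4.5]decane-4-carbaldehyde
Conditions: OsO4 (2 mol %), NaIO4, 2,6-lutidine, dioxane–H2O, rt
Reagents that add atoms: sodium periodate NaIO4, SMILES [Na+].[O-]I(=O)(=O)=O; osmium tetroxide OsO4, SMILES O=[Os](=O)(=O)=O
Why: Johnson–Lemieux oxidation: osmylation of the only alkene and periodate cleavage of the diol remove the terminal carbon and leave the C4 aldehyde; 2,6-lutidine buffers the medium so that the Meldrum's ring is not hydrolysed and C4, already in its preferred trans relationship to the C5 aryl, is not epimerised.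

**Step 6**
Reactants: 8 (1R,3S,4S)-1,3-bis[4-(benzyloxy)-3-methoxyphenyl]-8,8-dimethyl-6,10-dioxo-2,7,9-trioxaspiro[4.5]decane-4-carbaldehyde
Product: 11 (3aR,4S,6S,6aR)-4,6-bis[4-(benzyloxy)-3-methoxyphenyl]tetrahydro-1H,3H-furo[3,4-c]furan-1-one, via hydroxymethyl spiro-dione 9 (not isolated), via lactone acid 10 (not isolated)
Conditions: NaBH4, THF–EtOH, −20 → 0 °C; aq. NaH2PO4; then toluene, 90 °C
Reagents that add atoms: none
Why: Aldehyde reduction followed by intramolecular alcoholysis of the Meldrum's acid unit and decarboxylation of the resulting malonic-type acid: the C4 CH2O– arm can only reach the carbonyl on its own face of the spiro ring (5-exo-trig acylation with loss of acetone), and protonation of the lactone enol can only give the cis-fused bicyclo[3.3.0] system, so that C3 is set with its carbonyl carbon cis to the C4 arm and to the C2 aryl.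

**Step 7**
Reactants: 11 (3aR,4S,6S,6aR)-4,6-bis[4-(benzyloxy)-3-methoxyphenyl]tetrahydro-1H,3H-furo[3,4-c]furan-1-one
Product: 12 [(2S,3S,4R,5S)-2,5-bis[4-(benzyloxy)-3-methoxyphenyl]oxolane-3,4-diyl]dimethanol
Conditions: LiAlH4, THF, 0 °C; then H2O, aq. NaOH
Reagents that add atoms: none
Why: LiAlH4 reduction of the γ-lactone to the 1,4-diol; hydride addition is much faster than enolisation, so C3 is not epimerised, and no other group in the molecule is reducible.

**Step 8**
Reactants: 12 [(2S,3S,4R,5S)-2,5-bis[4-(benzyloxy)-3-methoxyphenyl]oxolane-3,4-diyl]dimethanol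
Product: 13 4,4'-[(2S,3S,4R,5S)-3,4-bis(hydroxymethyl)oxolane-2,5-diyl]bis(2-methoxyphenol)
Conditions: H2 (1 atm), 10% Pd/C, EtOAc, rt
Reagents that add atoms: none
Why: Catalytic hydrogenolysis: aryl benzyl ethers are cleaved much faster than the ring benzylic C–O bonds of the oxolane under 1 atm H2 in ethyl acetate, so both phenols are released without touching the ring or its four stereocentres.

**Compound list**
1 | 4-(benzyloxy)-3-methoxybenzaldehyde | COc1cc(C=O)ccc1OCc1ccccc1 | starting material
2 | diethyl prop-2-en-1-ylphosphonate (diethyl allylphosphonate) | C=CCP(=O)(OCC)OCC | starting material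
3 | 1-(benzyloxy)-4-[(1E)-buta-1,3-dien-1-yl]-2-methoxybenzene | COc1cc(/C=C/C=C)ccc1OCc1ccccc1 | intermediate
4 | (2R,3R)-2-[4-(benzyloxy)-3-methoxyphenyl]-3-ethenyloxirane (trans) | COc1cc([C@H]2O[C@@H]2C=C)ccc1OCc1ccccc1 | intermediate
5 | 2,2-dimethyl-1,3-dioxane-4,6-dione (Meldrum's acid) | CC1(C)OC(=O)CC(=O)O1 | starting material
6 | 5-[[4-(benzyloxy)-3-methoxyphenyl]methylidene]-2,2-dimethyl-1,3-dioxane-4,6-dione | COc1cc(C=C2C(=O)OC(C)(C)OC2=O)ccc1OCc1ccccc1 | intermediate
7 | (1R,3S,4S)-1,3-bis[4-(benzyloxy)-3-methoxyphenyl]-4-ethenyl-8,8-dimethyl-2,7,9-trioxaspiro[4.5]decane-6,10-dione | COc1cc([C@H]2O[C@H](c3ccc(OCc4ccccc4)c(OC)c3)[C@@H](C=C)C25C(=O)OC(C)(C)OC5=O)ccc1OCc1ccccc1 | intermediate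
8 | (1R,3S,4S)-1,3-bis[4-(benzyloxy)-3-methoxyphenyl]-8,8-dimethyl-6,10-dioxo-2,7,9-trioxaspiro[4.5]decane-4-carbaldehyde | COc1cc([C@H]2O[C@H](c3ccc(OCc4ccccc4)c(OC)c3)[C@@H](C=O)C25C(=O)OC(C)(C)OC5=O)ccc1OCc1ccccc1 | intermediate
9 | (1R,3S,4R)-1,3-bis[4-(benzyloxy)-3-methoxyphenyl]-4-(hydroxymethyl)-8,8-dimethyl-2,7,9-trioxaspiro[4.5]decane-6,10-dione | COc1cc([C@H]2O[C@H](c3ccc(OCc4ccccc4)c(OC)c3)[C@@H](CO)C25C(=O)OC(C)(C)OC5=O)ccc1OCc1ccccc1 | intermediate
10 | (3aR,4S,6R,6aR)-4,6-bis[4-(benzyloxy)-3-methoxyphenyl]-1-oxotetrahydro-1H,3H-furo[3,4-c]furan-6a(6H)-carboxylic acid | COc1cc([C@H]2O[C@H](c4ccc(OCc5ccccc5)c(OC)c4)[C@H]3COC(=O)[C@@]23C(=O)O)ccc1OCc1ccccc1 | intermediate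
11 | (3aR,4S,6S,6aR)-4,6-bis[4-(benzyloxy)-3-methoxyphenyl]tetrahydro-1H,3H-furo[3,4-c]furan-1-one | COc1cc([C@H]2O[C@H](c4ccc(OCc5ccccc5)c(OC)c4)[C@H]3COC(=O)[C@@H]23)ccc1OCc1ccccc1 | intermediate
12 | [(2S,3S,4R,5S)-2,5-bis[4-(benzyloxy)-3-methoxyphenyl]oxolane-3,4-diyl]dimethanol | COc1cc([C@H]2O[C@H](c3ccc(OCc4ccccc4)c(OC)c3)[C@@H](CO)[C@H]2CO)ccc1OCc1ccccc1 | intermediate
13 | 4,4'-[(2S,3S,4R,5S)-3,4-bis(hydroxymethyl)oxolane-2,5-diyl]bis(2-methoxyphenol) | COc1cc([C@H]2O[C@H](c3ccc(O)c(OC)c3)[C@@H](CO)[C@H]2CO)ccc1O | target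

**Count**
Total: 8 steps. Longest linear sequence: 7 steps (steps 1, 2, 4, 5, 6, 7, 8).

**Steps most likely to fail**

Step 4. The two C2-epimeric zwitterions may close at similar rates, or the closure that places both aryl groups pseudo-equatorial (2,5-cis) may win, so that facial discrimination at C2 is poor. The alkoxy π-allyl intermediate may also leak to the aryl allyl ketone by hydride shift.
Fallback (sets out from 1, returns at 11): C2 is set last, by hydride delivery to a bicyclic oxocarbenium ion, instead of in the annulation.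
- An Evans syn-aldol reaction of 1 with (S)-4-benzyl-3-(pent-4-enoyl)oxazolidin-2-one (Bu2BOTf, iPr2NEt, CH2Cl2, −78 → 0 °C) should give the syn-aldol imide F1, which fixes C5 and C4.
- Silylation (t-BuMe2SiOTf, 2,6-lutidine) gives the silyl ether F2.
- LiBH4 (THF, H2O, 0 °C) removes the auxiliary and gives the primary alcohol F3.
- Cleavage of the terminal alkene (OsO4, NaIO4, 2,6-lutidine) and oxidation of the resulting lactol (TEMPO, PhI(OAc)2) give the β-substituted γ-lactone F4.
- Claisen acylation of its lithium enolate (LiN(iPr)2, 2.2 equiv, THF, −78 → 0 °C; methyl 4-(benzyloxy)-3-methoxybenzoate) gives the α-aroyl lactone F5.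
- Desilylation (Bu4NF, AcOH) lets the benzylic hydroxyl close onto the ketone, after equilibration of the β-keto lactone centre, to the cis-fused hemiketal F6.
- Et3SiH, BF3·OEt2 (CH2Cl2, −78 °C) reduces the derived oxocarbenium ion from the convex face. This places the C2 aryl on the concave face, cis to C3, and gives 11.

Step 2. The dioxirane may attack the terminal double bond of the aryl diene instead of the styrenyl one, or the acid-labile electron-rich aryl epoxide may open or rearrange during isolation.
Fallback (sets out from 1, returns at 4): the epoxide oxygen is placed on an enal, which has only one alkene.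
- Wittig homologation of 1 with Ph3P=CHCHO (toluene, 80 °C) gives the (E)-cinnamaldehyde F7.
- Iminium-catalysed epoxidation with (S)-2-[bis(3,5-bis(trifluoromethyl)phenyl)(trimethylsilyloxy)methyl]pyrrolidine (10 mol %) and aqueous H2O2 (CH2Cl2, rt) gives the (2S,3R)-epoxy aldehyde F8.
- Immediate methylenation with Ph3P=CH2 (from Ph3PCH3Br and KN(SiMe3)2, THF, −78 °C) gives 4.

Step 6. Thermal decarboxylation passes through the lactone enol, whose β-elimination of O1 would open the oxolane and erode C2. The free acid may also promote benzylic ionisation on heating.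
Fallback (sets out from 10, returns at 11): radical decarboxylation at room temperature.
- Acid 10, isolated after the borohydride and lactonisation stage, is coupled with N-hydroxypyridine-2-thione and dicyclohexylcarbodiimide (CH2Cl2, 0 °C, dark) to give the Barton ester F9.
- Irradiation with visible light in the presence of t-BuSH expels CO2. The ring-fusion radical takes hydrogen from the thiol on the convex face, which can only give the cis-fused lactone 11.

**Further compounds**
F1 | step 4 | (4S)-4-benzyl-3-[(2S,3S)-3-[4-(benzyloxy)-3-methoxyphenyl]-3-hydroxy-2-(prop-2-en-1-yl)propanoyl]-1,3-oxazolidin-2-one | C=CC[C@H](C(=O)N1C(=O)OC[C@@H]1Cc1ccccc1)[C@H](O)c1ccc(OCc2ccccc2)c(OC)c1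
F2 | step 4 | (4S)-4-benzyl-3-[(2S,3S)-3-[4-(benzyloxy)-3-methoxyphenyl]-3-[(tert-butyldimethylsilyl)oxy]-2-(prop-2-en-1-yl)propanoyl]-1,3-oxazolidin-2-one | C=CC[C@H](C(=O)N1C(=O)OC[C@@H]1Cc1ccccc1)[C@H](O[Si](C)(C)C(C)(C)C)c1ccc(OCc2ccccc2)c(OC)c1
F3 | step 4 | (2R)-2-[(S)-[4-(benzyloxy)-3-methoxyphenyl][(tert-butyldimethylsilyl)oxy]methyl]pent-4-en-1-ol | C=CC[C@H](CO)[C@H](O[Si](C)(C)C(C)(C)C)c1ccc(OCc2ccccc2)c(OC)c1
F4 | step 4 | (4R)-4-[(S)-[4-(benzyloxy)-3-methoxyphenyl][(tert-butyldimethylsilyl)oxy]methyl]oxolan-2-one | O=C1C[C@H](CO1)[C@H](O[Si](C)(C)C(C)(C)C)c1ccc(OCc2ccccc2)c(OC)c1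
F5 | step 4 | (4R)-3-[4-(benzyloxy)-3-methoxybenzoyl]-4-[(S)-[4-(benzyloxy)-3-methoxyphenyl][(tert-butyldimethylsilyl)oxy]methyl]oxolan-2-one (C3 epimerisable) | O=C1OC[C@H]([C@H](O[Si](C)(C)C(C)(C)C)c2ccc(OCc3ccccc3)c(OC)c2)C1C(=O)c1ccc(OCc2ccccc2)c(OC)c1
F6 | step 4 | (3aR,4S,6aR)-4,6-bis[4-(benzyloxy)-3-methoxyphenyl]-6-hydroxytetrahydro-1H,3H-furo[3,4-c]furan-1-one (hemiketal; C6 anomers) | COc1cc(C2(O)O[C@H](c4ccc(OCc5ccccc5)c(OC)c4)[C@H]3COC(=O)[C@@H]23)ccc1OCc1ccccc1
F7 | step 2 | (2E)-3-[4-(benzyloxy)-3-methoxyphenyl]prop-2-enal | COc1cc(/C=C/C=O)ccc1OCc1ccccc1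
F8 | step 2 | (2S,3R)-3-[4-(benzyloxy)-3-methoxyphenyl]oxirane-2-carbaldehyde | COc1cc([C@H]2O[C@@H]2C=O)ccc1OCc1ccccc1
F9 | step 6 | 2-thioxopyridin-1(2H)-yl (3aR,4S,6R,6aS)-4,6-bis[4-(benzyloxy)-3-methoxyphenyl]-1-oxotetrahydro-1H,3H-furo[3,4-c]furan-6a(6H)-carboxylate | COc1cc([C@H]2O[C@H](c4ccc(OCc5ccccc5)c(OC)c4)[C@H]3COC(=O)[C@@]23C(=O)ON6C=CC=CC6=S)ccc1OCc1ccccc1
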